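**Retrosynthetic overview**
- Feature: each ring is a hexasubstituted 2-hydroxy-1,4-benzoquinone (C1=O, C2–OH, C3–CH3, C4=O, C5 = ring-to-ring carbon, C6 = arylethyl carbon). The run C6–C5–C5'–C6' with its two 2-(2-methoxyphenyl)ethyl chains has the connectivity of a symmetrical octa-3,5-diyne, and the para pair C1/C4 is what a carbene carbon and a CO ligand bring in.
- Target ⇒ bis(2-ethoxyquinone), with C2–OEt as a vinylogous ester ⇒ biaryl bis(4-methoxyphenol), which becomes the quinone by oxidative demethylation in the forward sense.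
- Biaryl ⇒ 1,8-bis(2-methoxyphenyl)octa-3,5-diyne + two (2-ethoxybut-2-enylidene)(methoxy)chromium carbenes, cutting C1–C6, C5–C4 and C4–C3 in each ring. In the forward sense, the first carbocycle forms on one triple bond and the second on the resulting aryl alkyne, in one flask.
- Diyne ⇒ oxidative dimerisation of 4-(2-methoxyphenyl)but-1-yne ⇒ 2-methoxybenzyl bromide + lithiated 1-(trimethylsilyl)propyne. Carbene ⇒ α-lithiated cis-ethyl prop-1-enyl ether + Cr(CO)6 + Me3OBF4.

Key step: step 5

Remark 1: the target SMILES has no stereocentre and no descriptor for the hindered C5–C5' axis, so the axis is taken as racemic.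
Remark 2: ethyl prop-1-enyl ether is sold as a cis/trans mixture; the cis isomer is taken as the one that is α-lithiated at a useful rate, and the trans isomer should stay behind and leave with the volatiles.
Remark 3: chromium carbonyl SMILES are written with Cr=C=O bonds as a drawing convention.

**Step 1**
Reactants: 1 1-(trimethylsilyl)prop-1-yne; 2 2-methoxybenzyl bromide
Product: 4 [4-(2-methoxyphenyl)but-1-yn-1-yl]trimethylsilane, via 3-lithio-1-(trimethylsilyl)prop-1-yne 3 (not isolated)
Conditions: n-BuLi, THF, −78 °C; then 2, −78 °C → rt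
Reagents that add atoms: none
Why: Propargylic lithiation followed by SN2 alkylation with a reactive benzylic bromide, in which the silyl cap blocks the acetylenic terminus and disfavours the allenic alkylation mode.

**Step 2**
Reactants: 4 [4-(2-methoxyphenyl)but-1-yn-1-yl]trimethylsilane
Product: 5 1-(but-3-yn-1-yl)-2-methoxybenzene
Conditions: K2CO3 (0.2 equiv), MeOH, rt
Reagents that add atoms: none
Why: Base-catalysed methanolysis of the C(sp)–Si bond (protodesilylation) should free the terminal alkyne without touching the aryl ether or the chain.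

**Step 3**
Reactants: 5 1-(but-3-yn-1-yl)-2-methoxybenzene (two molecules)
Product: 6 1,8-bis(2-methoxyphenyl)octa-3,5-diyne
Conditions: CuCl (10 mol %), TMEDA (20 mol %), O2 (1 atm), acetone, rt
Reagents that add atoms: none
Why: Glaser–Hay oxidative homocoupling through the copper acetylide forms the future C5–C5' bond, and 5 holds no other group that is oxidised under these conditions.

**Step 4**
Reactants: 7 cis-ethyl prop-1-enyl ether (1.5 equiv, from the commercial mixture); 8 chromium hexacarbonyl, Cr(CO)6
Product: 11 pentacarbonyl[(Z)-2-ethoxy-1-methoxybut-2-en-1-ylidene]chromium, via (Z)-1-ethoxyprop-1-en-1-yllithium 9 (not isolated), via lithium acylchromate 10 (not isolated)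
Conditions: t-BuLi, THF–pentane, −78 → −5 °C; 8, Et2O, 0 °C → rt; evaporate; Me3OBF4, CH2Cl2, 0 °C → rt
Reagents that add atoms: trimethyloxonium tetrafluoroborate, C[O+](C)C.F[B-](F)(F)F
Why: Fischer carbene synthesis: the vinylic C–H next to oxygen of the cis enol ether is removed with retention of geometry, the vinyllithium adds to a CO ligand of 8, and O-methylation of the acylchromate by the hard Meerwein salt should give 11 with methyl trans to the carbene carbon.

**Step 5**
Reactants: 6 1,8-bis(2-methoxyphenyl)octa-3,5-diyne; 11 pentacarbonyl[(Z)-2-ethoxy-1-methoxybut-2-en-1-ylidene]chromium (2.5 equiv)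
Product: 13 4,4'-diethoxy-5,5'-dimethoxy-6,6'-bis[2-(2-methoxyphenyl)ethyl]-3,3'-dimethyl-[1,1'-biphenyl]-2,2'-diol, via ortho-alkynylphenol mono-adduct 12 (not isolated)
Conditions: 11 added in two portions, degassed THF (0.3 M in 6), 55 °C, Ar; then air, Et2O, rt
Reagents that add atoms: none
Why: Heating expels one cis CO from 11, a triple bond of 6 takes the free site and inserts into Cr=C so that C1–C6 forms and the inner alkyne carbon C5 becomes the new chromium-bound vinylcarbene carbon, and migration of a CO ligand onto C5 forms C5–C4 as a chromium-held dienylketene. Each of the two carbocycles then closes in the same mode, a 6π electrocyclisation of that dienylketene joining the ketene carbon C4 to the propenyl terminus C3, and the cyclohexadienone enolises through its C3–H to the 4-methoxyphenol; 12 repeats the sequence at its remaining triple bond with a second molecule of 11. The closest known reaction type is the Dötz benzannulation of alkenyl(alkoxy)carbene chromium complexes with internal alkynes, which has also been carried through twice on 1,4-disubstituted buta-1,3-diynes to give 2,2'-biaryldiols. The selectivity needed is regiochemical, C5 and not C6 having to end next to the CO-derived C4: in the first round this rests on conjugation of the alkynyl group with the developing vinylcarbene carbon outweighing its small steric demand, and in the second round the hexasubstituted aryl group of 12 is by far the larger alkyne substituent and takes the place next to C4' for steric reasons. The methyl group of 11 lies trans to the carbene carbon, so C3 turns its hydrogen inward and the closure is not hindered, while C2 carries the ethoxy group into place without taking part. No stereocentre is formed and the hindered C5–C5' axis arises as the racemate.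

**Step 6**
Reactants: 13 4,4'-diethoxy-5,5'-dimethoxy-6,6'-bis[2-(2-methoxyphenyl)ethyl]-3,3'-dimethyl-[1,1'-biphenyl]-2,2'-diol
Product: 14 4,4'-diethoxy-2,2'-bis[2-(2-methoxyphenyl)ethyl]-5,5'-dimethyl-[1,1'-bi(cyclohexa-1,4-diene)]-3,3',6,6'-tetraone
Conditions: (NH4)2Ce(NO3)6 (4.4 equiv), MeCN–H2O, 0 °C
Reagents that add atoms: water, O
Why: Oxidative demethylation of a 4-methoxyphenol by a one-electron oxidant: two electrons leave each central ring, water adds at C1 and methanol departs, while the monomethoxy side-chain rings are much harder to oxidise and the C2 ethoxy group stays as a vinylogous ester.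

**Step 7**
Reactants: 14 4,4'-diethoxy-2,2'-bis[2-(2-methoxyphenyl)ethyl]-5,5'-dimethyl-[1,1'-bi(cyclohexa-1,4-diene)]-3,3',6,6'-tetraone
Product: 16 4,4'-dihydroxy-2,2'-bis[2-(2-methoxyphenyl)ethyl]-5,5'-dimethyl-[1,1'-bi(cyclohexa-1,4-diene)]-3,3',6,6'-tetraone (target), via disodium bis(quinonolate) 15 (not isolated)
Conditions: 1 M aq NaOH, THF–EtOH, rt, Ar; then 1 M HCl
Reagents that add atoms: sodium hydroxide, [Na+].[OH-]
Why: Addition–elimination at a vinylogous ester: hydroxide adds at C2, which is β to C4=O, ethoxide leaves, the delocalised hydroxyquinone anion resists further attack because no ring position is free, the aryl methyl ethers are inert to aqueous base, and acid releases 16.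

**Compound list**
1 | 1-(trimethylsilyl)prop-1-yne | CC#C[Si](C)(C)C | starting material
2 | 2-methoxybenzyl bromide | COc1ccccc1CBr | starting material
3 | 3-lithio-1-(trimethylsilyl)prop-1-yne | [Li]CC#C[Si](C)(C)C | intermediate
4 | [4-(2-methoxyphenyl)but-1-yn-1-yl]trimethylsilane | COc1ccccc1CCC#C[Si](C)(C)C | intermediate
5 | 1-(but-3-yn-1-yl)-2-methoxybenzene | COc1ccccc1CCC#C | intermediate
6 | 1,8-bis(2-methoxyphenyl)octa-3,5-diyne | COc1ccccc1CCC#CC#CCCc1ccccc1OC | intermediate
7 | cis-ethyl prop-1-enyl ether | CCO/C=C\C | starting material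
8 | chromium hexacarbonyl, Cr(CO)6 | O=C=[Cr](=C=O)(=C=O)(=C=O)(=C=O)=C=O | starting material
9 | (Z)-1-ethoxyprop-1-en-1-yllithium | CCO/C([Li])=C\C | intermediate
10 | lithium pentacarbonyl[(Z)-2-ethoxybut-2-enoyl]chromate | CCO/C(=C\C)C([O-])=[Cr](=C=O)(=C=O)(=C=O)(=C=O)=C=O.[Li+] | intermediate
11 | pentacarbonyl[(Z)-2-ethoxy-1-methoxybut-2-en-1-ylidene]chromium | CCO/C(=C\C)C(OC)=[Cr](=C=O)(=C=O)(=C=O)(=C=O)=C=O | intermediate
12 | 3-ethoxy-4-methoxy-5-[2-(2-methoxyphenyl)ethyl]-6-[4-(2-methoxyphenyl)but-1-yn-1-yl]-2-methylphenol | COc1ccccc1CCC#Cc1c(O)c(C)c(OCC)c(OC)c1CCc1ccccc1OC | intermediate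
13 | 4,4'-diethoxy-5,5'-dimethoxy-6,6'-bis[2-(2-methoxyphenyl)ethyl]-3,3'-dimethyl-[1,1'-biphenyl]-2,2'-diol (racemic axis) | COc1ccccc1CCc1c(OC)c(OCC)c(C)c(O)c1-c1c(O)c(C)c(OCC)c(OC)c1CCc1ccccc1OC | intermediate
14 | 4,4'-diethoxy-2,2'-bis[2-(2-methoxyphenyl)ethyl]-5,5'-dimethyl-[1,1'-bi(cyclohexa-1,4-diene)]-3,3',6,6'-tetraone | COc1ccccc1CCC1=C(C2=C(CCc3ccccc3OC)C(=O)C(OCC)=C(C)C2=O)C(=O)C(C)=C(OCC)C1=O | intermediate
15 | disodium salt of 16 | COc1ccccc1CCC1=C(C2=C(CCc3ccccc3OC)C(=O)C([O-])=C(C)C2=O)C(=O)C(C)=C([O-])C1=O.[Na+].[Na+] | intermediate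
16 | 4,4'-dihydroxy-2,2'-bis[2-(2-methoxyphenyl)ethyl]-5,5'-dimethyl-[1,1'-bi(cyclohexa-1,4-diene)]-3,3',6,6'-tetraone | COc1ccccc1CCC1=C(C2=C(CCc3ccccc3OC)C(=O)C(O)=C(C)C2=O)C(=O)C(C)=C(O)C1=O | target

**Total step count:** 7. **Longest linear sequence:** 6 (steps 1, 2, 3, 5, 6, 7).

**Steps most likely to fail**

**Step 5.**
- What may go wrong: the first triple bond may insert in the opposite sense, so that the chain-bearing carbon and not the inner carbon ends next to the CO-derived carbon.
- The reaction may stall after one annulation, because the remaining triple bond is shielded while the carbene decays thermally.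
- The new phenol oxygen may attack the neighbouring triple bond.
- The fallback sets out from 4 and 11 and comes back to the route at 14. It makes the ring-to-ring bond after the rings instead of before them.
- Silylalkyne 4 is benzannulated once with 11 (THF, 60 °C, then air). Silyl-capped alkynes place the silicon-bearing carbon on the ketene carbon, so silicon should mark C5 and give 3-ethoxy-4-methoxy-5-[2-(2-methoxyphenyl)ethyl]-2-methyl-6-(trimethylsilyl)phenol F1.
- O-Methylation (MeI, K2CO3, acetone) should give {4-ethoxy-2,5-dimethoxy-6-[2-(2-methoxyphenyl)ethyl]-3-methylphenyl}trimethylsilane F2.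
- Ipso-iododesilylation (ICl, 1.0 equiv, CH2Cl2, −78 °C) should give 1-ethoxy-4-iodo-2,5-dimethoxy-3-[2-(2-methoxyphenyl)ethyl]-6-methylbenzene F3.
- Ullmann homocoupling (Cu powder, DMF, 150 °C) should give 4,4'-diethoxy-2,2',5,5'-tetramethoxy-6,6'-bis[2-(2-methoxyphenyl)ethyl]-3,3'-dimethyl-1,1'-biphenyl F4.
- Oxidative demethylation of both 1,4-dimethoxy rings with (NH4)2Ce(NO3)6 in MeCN–H2O then leads to 14.

**Step 4.**
- What may go wrong: allylic instead of vinylic deprotonation, incomplete metalation that leaves t-BuLi to attack 8, and erosion of the alkene geometry.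
- The fallback sets out from 8, which it keeps as the chromium source. It takes commercial ethoxyacetylene F5 in place of 7 and comes back to the route at 9. C–H deprotonation is replaced by hydrometalation and tin–lithium exchange.
- Ethoxyacetylene F5 is deprotonated (n-BuLi, THF, −78 °C) to lithium ethoxyacetylide F6 and C-methylated (MeI) to 1-ethoxyprop-1-yne F7.
- Syn hydrostannation follows (Bu3SnH, Pd(PPh3)4 cat., THF, 0 °C). With alkynyl ethers this puts tin on the oxygen-bearing carbon, so it should give (E)-tributyl(1-ethoxyprop-1-en-1-yl)stannane F8 with ethoxy and methyl cis.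
- Exchange with n-BuLi (THF, −78 °C) proceeds with retention and should deliver 9 free of allylic isomers, ready for addition to 8.

**Step 7.**
- What may go wrong: base-induced tautomerisation of the alkylquinone to a quinone methide followed by oligomerisation, and oxidative decay of the electron-rich anion.
- The fallback sets out from 14 and comes back to the route at 16. It cleaves the O–CH2CH3 bond instead of the C2–O bond and uses no base.
- BCl3 (CH2Cl2, −78 → 0 °C) should chelate between the C1 carbonyl and the ethoxy oxygen, and chloride then attacks the ethyl carbon in an SN2 dealkylation. This gives the bis(dichloroboryl) ether of the target F9, while the unchelated aryl methyl ethers stay intact.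
- Aqueous work-up releases 16.

**Further compounds**
F1 | step 5 | 3-ethoxy-4-methoxy-5-[2-(2-methoxyphenyl)ethyl]-2-methyl-6-(trimethylsilyl)phenol | COc1ccccc1CCc1c(OC)c(OCC)c(C)c(O)c1[Si](C)(C)C
F2 | step 5 | {4-ethoxy-2,5-dimethoxy-6-[2-(2-methoxyphenyl)ethyl]-3-methylphenyl}trimethylsilane | COc1ccccc1CCc1c(OC)c(OCC)c(C)c(OC)c1[Si](C)(C)C
F3 | step 5 | 1-ethoxy-4-iodo-2,5-dimethoxy-3-[2-(2-methoxyphenyl)ethyl]-6-methylbenzene | COc1ccccc1CCc1c(OC)c(OCC)c(C)c(OC)c1I
F4 | step 5 | 4,4'-diethoxy-2,2',5,5'-tetramethoxy-6,6'-bis[2-(2-methoxyphenyl)ethyl]-3,3'-dimethyl-1,1'-biphenyl | COc1ccccc1CCc1c(OC)c(OCC)c(C)c(OC)c1-c1c(OC)c(C)c(OCC)c(OC)c1CCc1ccccc1OC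
F5 | step 4 | ethoxyacetylene | C#COCC
F6 | step 4 | lithium ethoxyacetylide | [Li]C#COCC
F7 | step 4 | 1-ethoxyprop-1-yne | CC#COCC
F8 | step 4 | (E)-tributyl(1-ethoxyprop-1-en-1-yl)stannane | CCO/C(=C\C)[Sn](CCCC)(CCCC)CCCC
F9 | step 7 | bis(dichloroboryl) ether of the target | COc1ccccc1CCC1=C(C2=C(CCc3ccccc3OC)C(=O)C(OB(Cl)Cl)=C(C)C2=O)C(=O)C(C)=C(OB(Cl)Cl)C1=O
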